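**Retrosynthetic overview**
- The target comes from its 7‑O‑MOM ether by mild acidic methanolysis (last step).
- Ring C is the only ring built and is closed last through the C3–C4 bond. The ring A aldehyde, as a carbene‑bound acyl anion equivalent, adds 1,6 to a para‑quinone methide unveiled on ring B by fluoride (aryl silyl ether plus benzylic acetate). This step sets C3 as (R).
- The two prenyl groups are installed together on a dibromide by a twofold Stille coupling.
- The O1–C2 bond comes from opening a ring B aryl oxirane with the ring A salicylaldehyde phenol, followed by acetylation in the same flask.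
- Rings A and B are bought: 5‑bromo‑2,4‑dihydroxybenzaldehyde and 3‑bromo‑4‑hydroxybenzaldehyde.

**Assumptions**
- The SMILES is read as the (3R)‑isoflavanone: 7,4'‑dihydroxy‑6,3'‑diprenyl, no 5‑OH.
- Simple reagents (MOMCl, TBSCl, trimethylsulfonium iodide, Ac2O, the prenylstannane) are given under "Reagents that add atoms" and are not numbered.
- "Aminoindanol triazolium salt" in step 6 means (5aS,10bR)‑2‑(pentafluorophenyl)‑5a,10b‑dihydro‑4H,6H‑indeno[2,1‑b][1,2,4]triazolo[4,3‑d][1,4]oxazin‑2‑ium tetrafluoroborate. Its sense of induction is assigned only by analogy with chromanone‑forming Stetter closures and must be confirmed on the first run (chiral HPLC, ECD). The mirror‑image salt is equally available and would replace it with no other change.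

**Step 1**
Reactants: 1 5‑bromo‑2,4‑dihydroxybenzaldehyde
Product: 2 5‑bromo‑2‑hydroxy‑4‑(methoxymethoxy)benzaldehyde
Conditions: MOMCl (1.05 equiv), K2CO3 (1.5 equiv), acetone, 0 °C to rt
Reagents that add atoms: chloromethyl methyl ether, COCCl
Why: Williamson etherification is selective for the 4‑OH because it is the more acidic, non‑chelated phenol, while the 2‑OH is held in a hydrogen bond to the formyl group.

**Step 2**
Reactants: 3 3‑bromo‑4‑hydroxybenzaldehyde
Product: 4 3‑bromo‑4‑[(tert‑butyldimethylsilyl)oxy]benzaldehyde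
Conditions: TBSCl, imidazole, CH2Cl2, rt
Reagents that add atoms: tert‑butyldimethylsilyl chloride, CC(C)(C)[Si](C)(C)Cl
Why: Standard imidazole‑mediated phenol silylation; the aryl silyl ether later serves as the fluoride trigger for the quinone methide.

**Step 3**
Reactants: 4 3‑bromo‑4‑[(tert‑butyldimethylsilyl)oxy]benzaldehyde
Product: 5 rac‑2‑{3‑bromo‑4‑[(tert‑butyldimethylsilyl)oxy]phenyl}oxirane
Conditions: Me3SI (1.2 equiv), n‑BuLi (1.15 equiv), THF, −10 °C; then 4, −10 °C to rt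
Reagents that add atoms: trimethylsulfonium iodide, C[S+](C)C.[I-]
Why: Corey–Chaykovsky epoxidation with the ylide preformed, so no butyllithium meets the aryl bromide or the silyl ether; the epoxide is racemic, which is harmless because this carbon becomes planar in step 6.

**Step 4**
Reactants: 2 5‑bromo‑2‑hydroxy‑4‑(methoxymethoxy)benzaldehyde; 5 rac‑2‑{3‑bromo‑4‑[(tert‑butyldimethylsilyl)oxy]phenyl}oxirane
Product: 7 rac‑1‑{3‑bromo‑4‑[(tert‑butyldimethylsilyl)oxy]phenyl}‑2‑[4‑bromo‑2‑formyl‑5‑(methoxymethoxy)phenoxy]ethyl acetate, via secondary alcohol 6 (not isolated)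
Conditions: K2CO3 (0.3 equiv), DMF, 70 °C; then Ac2O, pyridine, DMAP (cat.), rt, same flask
Reagents that add atoms: acetic anhydride, CC(=O)OC(C)=O
Why: Base‑catalysed SN2 opening of the epoxide by the phenoxide at the unhindered terminal carbon gives the benzylic alcohol, which DMAP‑catalysed acetylation turns into the leaving group needed later.

**Step 5**
Reactants: 7 rac‑1‑{3‑bromo‑4‑[(tert‑butyldimethylsilyl)oxy]phenyl}‑2‑[4‑bromo‑2‑formyl‑5‑(methoxymethoxy)phenoxy]ethyl acetate
Product: 8 rac‑1‑{4‑[(tert‑butyldimethylsilyl)oxy]‑3‑(3‑methylbut‑2‑en‑1‑yl)phenyl}‑2‑[2‑formyl‑5‑(methoxymethoxy)‑4‑(3‑methylbut‑2‑en‑1‑yl)phenoxy]ethyl acetate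
Conditions: tributyl(prenyl)stannane (2.6 equiv), Pd(PPh3)4 (10 mol %), degassed DMF, 95 °C
Reagents that add atoms: tributyl(3‑methylbut‑2‑en‑1‑yl)stannane, CCCC[Sn](CCCC)(CCCC)CC=C(C)C
Why: Twofold Stille coupling under neutral conditions tolerates the aldehyde, MOM ether, silyl ether and acetate, and reductive elimination at the less substituted allyl terminus gives the linear prenyl groups.

**Step 6**
Reactants: 8 rac‑1‑{4‑[(tert‑butyldimethylsilyl)oxy]‑3‑(3‑methylbut‑2‑en‑1‑yl)phenyl}‑2‑[2‑formyl‑5‑(methoxymethoxy)‑4‑(3‑methylbut‑2‑en‑1‑yl)phenoxy]ethyl acetate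
Product: 10 (3R)‑3‑[4‑hydroxy‑3‑(3‑methylbut‑2‑en‑1‑yl)phenyl]‑7‑(methoxymethoxy)‑6‑(3‑methylbut‑2‑en‑1‑yl)‑2,3‑dihydro‑4H‑chromen‑4‑one, via para‑quinone methide 9 (not isolated)
Conditions: aminoindanol triazolium salt (15 mol %), CsF (1.1 equiv, solid), 18‑crown‑6 (20 mol %), THF (0.02 M), −20 to 0 °C; AcOH quench at 0 °C
Reagents that add atoms: none
Why: Proposed new method: fluoride removes the silyl group and the phenoxide expels acetate to give the quinone methide, and the chiral carbene turns the aldehyde into an acyl anion equivalent that attacks the exocyclic methide carbon intramolecularly (6‑exo) from the face left open by the indane wall, so C3 is set as (R) while ring B re‑aromatises and the liberated acetate is the only base left; the closest known reactions are carbene‑catalysed 1,6‑additions of aldehydes to stable para‑quinone methides, enantioselective intramolecular Stetter closures to 3‑substituted chroman‑4‑ones, and fluoride‑triggered quinone methide generation under carbene catalysis.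

**Step 7**
Reactants: 10 (3R)‑3‑[4‑hydroxy‑3‑(3‑methylbut‑2‑en‑1‑yl)phenyl]‑7‑(methoxymethoxy)‑6‑(3‑methylbut‑2‑en‑1‑yl)‑2,3‑dihydro‑4H‑chromen‑4‑one
Product: 11 (3R)‑7‑hydroxy‑3‑[4‑hydroxy‑3‑(3‑methylbut‑2‑en‑1‑yl)phenyl]‑6‑(3‑methylbut‑2‑en‑1‑yl)‑2,3‑dihydro‑4H‑chromen‑4‑one
Conditions: HCl (1.25 M in MeOH), MeOH/CH2Cl2, 0 °C to rt, stopped at full conversion; NaHCO3 quench
Reagents that add atoms: none
Why: Acid‑catalysed acetal exchange with methanol frees the 7‑OH, and the dilute, cold, base‑free medium is chosen to keep both prenyl groups from cyclising onto their neighbouring phenols and to leave the enolisable C3 centre untouched.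

**Compound list**
1 | 5‑bromo‑2,4‑dihydroxybenzaldehyde | O=Cc1cc(Br)c(O)cc1O | starting material
2 | 5‑bromo‑2‑hydroxy‑4‑(methoxymethoxy)benzaldehyde | O=Cc1cc(Br)c(OCOC)cc1O | intermediate
3 | 3‑bromo‑4‑hydroxybenzaldehyde | O=Cc1ccc(O)c(Br)c1 | starting material
4 | 3‑bromo‑4‑[(tert‑butyldimethylsilyl)oxy]benzaldehyde | O=Cc1ccc(O[Si](C)(C)C(C)(C)C)c(Br)c1 | intermediate
5 | rac‑2‑{3‑bromo‑4‑[(tert‑butyldimethylsilyl)oxy]phenyl}oxirane | CC(C)(C)[Si](C)(C)Oc1ccc(C2CO2)cc1Br | intermediate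
6 | rac‑5‑bromo‑2‑(2‑{3‑bromo‑4‑[(tert‑butyldimethylsilyl)oxy]phenyl}‑2‑hydroxyethoxy)‑4‑(methoxymethoxy)benzaldehyde | O=Cc1cc(Br)c(OCOC)cc1OCC(O)c1ccc(O[Si](C)(C)C(C)(C)C)c(Br)c1 | intermediate (not isolated)
7 | rac‑1‑{3‑bromo‑4‑[(tert‑butyldimethylsilyl)oxy]phenyl}‑2‑[4‑bromo‑2‑formyl‑5‑(methoxymethoxy)phenoxy]ethyl acetate | O=Cc1cc(Br)c(OCOC)cc1OCC(OC(C)=O)c1ccc(O[Si](C)(C)C(C)(C)C)c(Br)c1 | intermediate
8 | rac‑1‑{4‑[(tert‑butyldimethylsilyl)oxy]‑3‑(3‑methylbut‑2‑en‑1‑yl)phenyl}‑2‑[2‑formyl‑5‑(methoxymethoxy)‑4‑(3‑methylbut‑2‑en‑1‑yl)phenoxy]ethyl acetate | O=Cc1cc(CC=C(C)C)c(OCOC)cc1OCC(OC(C)=O)c1ccc(O[Si](C)(C)C(C)(C)C)c(CC=C(C)C)c1 | intermediate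
9 | 2‑{2‑[3‑(3‑methylbut‑2‑en‑1‑yl)‑4‑oxocyclohexa‑2,5‑dien‑1‑ylidene]ethoxy}‑4‑(methoxymethoxy)‑5‑(3‑methylbut‑2‑en‑1‑yl)benzaldehyde (alkene geometry not defined) | O=Cc1cc(CC=C(C)C)c(OCOC)cc1OCC=C1C=CC(=O)C(CC=C(C)C)=C1 | intermediate (not isolated)
10 | (3R)‑3‑[4‑hydroxy‑3‑(3‑methylbut‑2‑en‑1‑yl)phenyl]‑7‑(methoxymethoxy)‑6‑(3‑methylbut‑2‑en‑1‑yl)‑2,3‑dihydro‑4H‑chromen‑4‑one | CC(C)=CCc1cc([C@@H]2COc3cc(OCOC)c(CC=C(C)C)cc3C2=O)ccc1O | intermediate
11 | (3R)‑7‑hydroxy‑3‑[4‑hydroxy‑3‑(3‑methylbut‑2‑en‑1‑yl)phenyl]‑6‑(3‑methylbut‑2‑en‑1‑yl)‑2,3‑dihydro‑4H‑chromen‑4‑one | CC(C)=CCc1cc([C@@H]2COc3cc(O)c(CC=C(C)C)cc3C2=O)ccc1O | target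

**Step count**
Total: 7 steps. Longest linear sequence: 6 steps (3 → 4 → 5 → 7 → 8 → 10 → 11).

**Three steps most likely to fail**

Step 6. The quinone methide can tautomerise to the 4‑hydroxystyryl ether before it is captured, the carbene can add to it, the enantioselectivity is untested, and the α‑aryl ketone can racemise if excess base remains. Fallback: it sets out from 8 and comes back at 10. Compound 8 is cyclised under the same CsF trigger but with the achiral carbene from 2‑(pentafluorophenyl)‑6,7‑dihydro‑5H‑pyrrolo[2,1‑c][1,2,4]triazol‑2‑ium tetrafluoroborate at rt, where nothing is asked of the bond formation except ring closure. This gives the racemic 7‑O‑MOM isoflavanone F1. F1 is then reduced by transfer hydrogenation with RuCl(p‑cymene)[(R,R)‑TsDPEN] in HCO2H/Et3N (5:2). C3 epimerises through the enol faster than the ketone is reduced, so dynamic kinetic resolution funnels the material to the cis (3R,4R)‑isoflavan‑4‑ol F2; the prenyl alkenes are not touched. Oxidation of F2 with Dess–Martin periodinane and NaHCO3 in CH2Cl2 at 0 °C returns ketone 10 with C3 intact.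

Step 5. Two electron‑rich aryl bromides must both couple, α/γ scrambling of the prenyl group is possible at each site, and the benzylic acetate sits at 95 °C beside zerovalent palladium. Fallback: it sets out from 7 and comes back at 8. Compound 7 is coupled twice with allyltributylstannane and Pd(PPh3)4 in DMF, which has no regiochemical question, to give the rac bis‑allyl acetate F3. Twofold cross‑metathesis of F3 with 2‑methylbut‑2‑ene as co‑solvent and the second‑generation Grubbs catalyst RuCl2(=CHPh)(H2IMes)(PCy3) in CH2Cl2 at 40 °C turns both allyl groups into prenyl groups and gives 8.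

Step 4. The weakly nucleophilic salicylaldehyde phenoxide may open the electron‑rich styrene oxide partly at the benzylic carbon, and the aryl silyl ether may be lost in carbonate/DMF at 70 °C. Fallback: it sets out from 4 (and uses 2) and comes back at 7. Aldehyde 4 is methylenated with Ph3PCH3Br and KN(SiMe3)2 in THF to the silylated 2‑bromo‑4‑vinylphenol F4. Markovnikov acetoxybromination of F4 with NBS in AcOH places the acetate at the benzylic carbon and the bromide at the terminus, giving the rac 2‑bromo‑1‑arylethyl acetate F5. Phenol 2 is then alkylated with F5 at the primary bromide (K2CO3, NaI cat., acetone, 55 °C) to give 7 directly, with the regiochemistry fixed before the ether bond is made.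

**Further compounds**
F1 | step 6 | rac‑3‑[4‑hydroxy‑3‑(3‑methylbut‑2‑en‑1‑yl)phenyl]‑7‑(methoxymethoxy)‑6‑(3‑methylbut‑2‑en‑1‑yl)‑2,3‑dihydro‑4H‑chromen‑4‑one | CC(C)=CCc1cc(C2COc3cc(OCOC)c(CC=C(C)C)cc3C2=O)ccc1O
F2 | step 6 | (3R,4R)‑3‑[4‑hydroxy‑3‑(3‑methylbut‑2‑en‑1‑yl)phenyl]‑7‑(methoxymethoxy)‑6‑(3‑methylbut‑2‑en‑1‑yl)‑3,4‑dihydro‑2H‑chromen‑4‑ol | CC(C)=CCc1cc([C@@H]2COc3cc(OCOC)c(CC=C(C)C)cc3[C@@H]2O)ccc1O
F3 | step 5 | rac‑1‑{4‑[(tert‑butyldimethylsilyl)oxy]‑3‑(prop‑2‑en‑1‑yl)phenyl}‑2‑[2‑formyl‑5‑(methoxymethoxy)‑4‑(prop‑2‑en‑1‑yl)phenoxy]ethyl acetate | O=Cc1cc(CC=C)c(OCOC)cc1OCC(OC(C)=O)c1ccc(O[Si](C)(C)C(C)(C)C)c(CC=C)c1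
F4 | step 4 | (2‑bromo‑4‑ethenylphenoxy)(tert‑butyl)dimethylsilane | C=Cc1ccc(O[Si](C)(C)C(C)(C)C)c(Br)c1
F5 | step 4 | rac‑2‑bromo‑1‑{3‑bromo‑4‑[(tert‑butyldimethylsilyl)oxy]phenyl}ethyl acetate | CC(=O)OC(CBr)c1ccc(O[Si](C)(C)C(C)(C)C)c(Br)c1
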